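**Retrosynthetic overview**
1. Robustol 21 ⇐ its tri-O-methyl ether 19 by global BBr3 demethylation (last step).
2. 19 ⇐ seco bromophenol 18 by intramolecular Ullmann C–O coupling; this closes the 22-membered macrocycle, the only ring that is built (benzene rings A and B are bought in 3 and 11).
3. 18 ⇐ enone 14 (C=C hydrogenation, Wolff–Kishner reduction, MOM removal); 14 ⇐ methyl ketone 10 (ring A plus 13 tether carbons) + aldehyde 12 (ring B plus tether C1) by an intermolecular crossed aldol (Claisen–Schmidt) condensation that forms the C1–C2 bond of the tether.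
4. 10 ⇐ 3-bromo-5-methoxybenzaldehyde 3 + 11-bromoundecanoic acid 1 (Wittig, hydrogenation, Weinreb amide, MeMgBr); 12 ⇐ syringaldehyde 11 (MOM protection).
5. Ring order: rings A and B are preformed; the macrocycle is formed in step 11 of 12.

Assumption: robustol has no stereocentre and is achiral, so there is no enantiomer to select; 3-bromo-5-methoxybenzaldehyde is taken as a catalogue building block.

**Route**

Step 1
Reactants: 1 11-bromoundecanoic acid
Product: 2 (10-carboxydecyl)triphenylphosphonium bromide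
Conditions: PPh3 (1.05 equiv), MeCN, reflux, 48 h
Reagents that add atoms: triphenylphosphine, c1ccc(cc1)P(c1ccccc1)c1ccccc1
Why: SN2 quaternisation of the phosphine by the unhindered primary bromide (phosphonium salt formation) is clean, and the free acid does not interfere.

Step 2
Reactants: 2 (10-carboxydecyl)triphenylphosphonium bromide; 3 3-bromo-5-methoxybenzaldehyde
Product: 5 (Z)-12-(3-bromo-5-methoxyphenyl)dodec-11-enoic acid, via carboxylate ylide 4 (not isolated)
Conditions: NaN(SiMe3)2 (2.3 equiv), THF, 0 °C; then 3, −78 °C → rt; 1 M HCl work-up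
Reagents that add atoms: none
Why: Wittig olefination of a non-enolisable aryl aldehyde by the non-stabilised carboxylate ylide leaves the aryl bromide untouched, and the Z/E mixture (Z major) is irrelevant because the alkene is saturated in step 3.

Step 3
Reactants: 5 (Z)-12-(3-bromo-5-methoxyphenyl)dodec-11-enoic acid
Product: 6 12-(3-bromo-5-methoxyphenyl)dodecanoic acid
Conditions: H2 (3 atm), RhCl(PPh3)3 (3 mol %), toluene/EtOH 1:1, 40 °C
Reagents that add atoms: none
Why: Homogeneous hydrogenation with RhCl(PPh3)3 saturates the disubstituted styrene-type alkene without the C–Br hydrogenolysis that Pd/C would cause, and both alkene isomers converge.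

Step 4
Reactants: 6 12-(3-bromo-5-methoxyphenyl)dodecanoic acid
Product: 8 12-(3-bromo-5-methoxyphenyl)-N-methoxy-N-methyldodecanamide, via acyl imidazole 7 (not isolated)
Conditions: CDI (1.2 equiv), CH2Cl2, rt, 1 h; then MeNHOMe·HCl (1.5 equiv), rt, 12 h
Reagents that add atoms: N,O-dimethylhydroxylamine hydrochloride, CNOC.Cl
Why: Weinreb amide formation through the acyl imidazole is a mild, high-yielding amidation that needs no acid chloride.

Step 5
Reactants: 8 12-(3-bromo-5-methoxyphenyl)-N-methoxy-N-methyldodecanamide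
Product: 10 13-(3-bromo-5-methoxyphenyl)tridecan-2-one, via magnesium chelate 9 (not isolated)
Conditions: MeMgBr (1.5 equiv), THF, 0 °C; then 1 M HCl
Reagents that add atoms: methylmagnesium bromide, C[Mg]Br
Why: Weinreb ketone synthesis: the stable five-membered chelate stops the addition at the ketone stage, and MeMgBr at 0 °C does not exchange with the aryl bromide.

Step 6
Reactants: 11 syringaldehyde (4-hydroxy-3,5-dimethoxybenzaldehyde)
Product: 12 3,5-dimethoxy-4-(methoxymethoxy)benzaldehyde
Conditions: MOMCl (1.5 equiv), K2CO3 (2 equiv), acetone, 0 °C → rt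
Reagents that add atoms: chloromethyl methyl ether, COCCl
Why: Williamson-type O-alkylation (MOM protection) masks the acidic phenol, whose phenoxide would deactivate the aldehyde in step 7, with an acetal that survives base, hydrogenation and Wolff–Kishner conditions.

Step 7 (key fragment union)
Reactants: 10 13-(3-bromo-5-methoxyphenyl)tridecan-2-one; 12 3,5-dimethoxy-4-(methoxymethoxy)benzaldehyde (1.3 equiv)
Product: 14 (E)-14-(3-bromo-5-methoxyphenyl)-1-[3,5-dimethoxy-4-(methoxymethoxy)phenyl]tetradec-1-en-3-one, via aldol adduct 13 (not isolated)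
Conditions: NaOH (2 equiv, 10 % aq), EtOH/THF, rt → 40 °C, 24–48 h
Reagents that add atoms: none
Why: Claisen–Schmidt crossed aldol condensation: only the ketone can enolise and only the aryl aldehyde is electrophilic, and under hydroxide the reversible aldol is funnelled through the methyl-side adduct because only it dehydrates readily (E1cB) to the conjugated (E)-enone; the carbinol centre of racemic 13 is erased on dehydration.

Step 8
Reactants: 14 (E)-14-(3-bromo-5-methoxyphenyl)-1-[3,5-dimethoxy-4-(methoxymethoxy)phenyl]tetradec-1-en-3-one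
Product: 15 14-(3-bromo-5-methoxyphenyl)-1-[3,5-dimethoxy-4-(methoxymethoxy)phenyl]tetradecan-3-one
Conditions: H2 (4 atm), RhCl(PPh3)3 (5 mol %), toluene/EtOH 1:1, 50 °C
Reagents that add atoms: none
Why: Chemoselective homogeneous hydrogenation reduces only the conjugated C=C and leaves the ketone, the MOM acetal and the aryl bromide intact.

Step 9
Reactants: 15 14-(3-bromo-5-methoxyphenyl)-1-[3,5-dimethoxy-4-(methoxymethoxy)phenyl]tetradecan-3-one
Product: 17 1-bromo-3-{14-[3,5-dimethoxy-4-(methoxymethoxy)phenyl]tetradecyl}-5-methoxybenzene, via hydrazone 16 (not isolated)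
Conditions: N2H4·H2O (10 equiv), KOH (6 equiv), diethylene glycol, 130 °C, 2 h; then distil to 200 °C, 4 h
Reagents that add atoms: none
Why: Wolff–Kishner reduction (Huang–Minlon procedure) of an unhindered dialkyl ketone is dependable, and the non-activated aryl bromide, the aryl methyl ethers and the base-stable MOM acetal tolerate hot KOH.

Step 10
Reactants: 17 1-bromo-3-{14-[3,5-dimethoxy-4-(methoxymethoxy)phenyl]tetradecyl}-5-methoxybenzene
Product: 18 4-[14-(3-bromo-5-methoxyphenyl)tetradecyl]-2,6-dimethoxyphenol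
Conditions: conc. HCl (cat.), MeOH/THF, 50 °C
Reagents that add atoms: none
Why: Acid-catalysed acetal cleavage (transacetalisation to methanol) frees the phenol while the methyl ethers and the aryl bromide are inert.

Step 11 (macrocyclisation)
Reactants: 18 4-[14-(3-bromo-5-methoxyphenyl)tetradecyl]-2,6-dimethoxyphenol
Product: 19 robustol tri-O-methyl ether (22-membered macrocyclic diaryl ether)
Conditions: CuI (0.5 equiv), picolinic acid (1.0 equiv), K3PO4 (3 equiv), degassed DMSO, 90 °C, Ar; syringe-pump addition of 18 over 20 h (final 2 mM)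
Reagents that add atoms: none
Why: Intramolecular Ullmann diaryl ether synthesis with the CuI/picolinic acid system, which accepts di-ortho-substituted phenols and plain aryl bromides; high dilution favours closure of the strain-free 22-membered ring over oligomers.

Step 12
Reactants: 19 robustol tri-O-methyl ether
Product: 21 robustol, via tris(dibromoboryl) ether 20 (not isolated)
Conditions: BBr3 (9 equiv), CH2Cl2, −78 °C → rt, 12 h; then H2O, 0 °C
Reagents that add atoms: none
Why: Lewis-acid cleavage of aryl methyl ethers with BBr3 removes all three methyl groups while the diaryl ether C–O bonds stay intact.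

**Compound list**
1 | 11-bromoundecanoic acid | OC(=O)CCCCCCCCCCBr | starting material
2 | (10-carboxydecyl)triphenylphosphonium bromide | OC(=O)CCCCCCCCCC[P+](c1ccccc1)(c1ccccc1)c1ccccc1.[Br-] | intermediate
3 | 3-bromo-5-methoxybenzaldehyde | COc1cc(Br)cc(C=O)c1 | starting material
4 | sodium 11-(triphenylphosphoranylidene)undecanoate, carboxylate ylide (not isolated) | [Na+].[O-]C(=O)CCCCCCCCCC=P(c1ccccc1)(c1ccccc1)c1ccccc1 | intermediate
5 | (Z)-12-(3-bromo-5-methoxyphenyl)dodec-11-enoic acid (Z major, some E) | COc1cc(Br)cc(c1)/C=C\CCCCCCCCCC(O)=O | intermediate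
6 | 12-(3-bromo-5-methoxyphenyl)dodecanoic acid | COc1cc(Br)cc(c1)CCCCCCCCCCCC(O)=O | intermediate
7 | 1-[12-(3-bromo-5-methoxyphenyl)dodecanoyl]imidazole (not isolated) | COc1cc(Br)cc(c1)CCCCCCCCCCCC(=O)n1ccnc1 | intermediate
8 | 12-(3-bromo-5-methoxyphenyl)-N-methoxy-N-methyldodecanamide | COc1cc(Br)cc(c1)CCCCCCCCCCCC(=O)N(C)OC | intermediate
9 | bromomagnesium alkoxide of the tetrahedral adduct of MeMgBr to 8, magnesium chelate (not isolated) | COc1cc(Br)cc(c1)CCCCCCCCCCCC(C)(O[Mg]Br)N(C)OC | intermediate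
10 | 13-(3-bromo-5-methoxyphenyl)tridecan-2-one | COc1cc(Br)cc(c1)CCCCCCCCCCCC(C)=O | intermediate
11 | syringaldehyde (4-hydroxy-3,5-dimethoxybenzaldehyde) | COc1cc(C=O)cc(OC)c1O | starting material
12 | 3,5-dimethoxy-4-(methoxymethoxy)benzaldehyde | COCOc1c(OC)cc(C=O)cc1OC | intermediate
13 | 14-(3-bromo-5-methoxyphenyl)-1-hydroxy-1-[3,5-dimethoxy-4-(methoxymethoxy)phenyl]tetradecan-3-one, racemic aldol adduct (not isolated) | COCOc1c(OC)cc(cc1OC)C(O)CC(=O)CCCCCCCCCCCc1cc(Br)cc(OC)c1 | intermediate
14 | (E)-14-(3-bromo-5-methoxyphenyl)-1-[3,5-dimethoxy-4-(methoxymethoxy)phenyl]tetradec-1-en-3-one | COCOc1c(OC)cc(cc1OC)/C=C/C(=O)CCCCCCCCCCCc1cc(Br)cc(OC)c1 | intermediate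
15 | 14-(3-bromo-5-methoxyphenyl)-1-[3,5-dimethoxy-4-(methoxymethoxy)phenyl]tetradecan-3-one | COCOc1c(OC)cc(cc1OC)CCC(=O)CCCCCCCCCCCc1cc(Br)cc(OC)c1 | intermediate
16 | hydrazone of 15 (not isolated) | COCOc1c(OC)cc(cc1OC)CCC(=NN)CCCCCCCCCCCc1cc(Br)cc(OC)c1 | intermediate
17 | 1-bromo-3-{14-[3,5-dimethoxy-4-(methoxymethoxy)phenyl]tetradecyl}-5-methoxybenzene | COCOc1c(OC)cc(cc1OC)CCCCCCCCCCCCCCc1cc(Br)cc(OC)c1 | intermediate
18 | 4-[14-(3-bromo-5-methoxyphenyl)tetradecyl]-2,6-dimethoxyphenol | COc1cc(cc(OC)c1O)CCCCCCCCCCCCCCc1cc(Br)cc(OC)c1 | intermediate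
19 | robustol tri-O-methyl ether | COc1cc2cc(c1)Oc1c(OC)cc(cc1OC)CCCCCCCCCCCCCC2 | intermediate
20 | tris(dibromoboryl) ether of robustol (not isolated) | BrB(Br)Oc1cc2cc(c1)Oc1c(OB(Br)Br)cc(cc1OB(Br)Br)CCCCCCCCCCCCCC2 | intermediate
21 | robustol | Oc1cc2cc(c1)Oc1c(O)cc(cc1O)CCCCCCCCCCCCCC2 | target

**Step count**
Total: 12 steps. Longest linear sequence: 11 steps (1 → 2 → 5 → 6 → 8 → 10 → 14 → 15 → 17 → 18 → 19 → 21); step 6 is a one-step side branch.

**Three steps most likely to fail, with fallbacks**

Step 11 (macrocyclic Ullmann coupling) is the main risk: the phenol is di-ortho-substituted and oxidisable, the bromide is not activated, and oligomerisation competes. The fallback leaves the Ullmann manifold for an oxidative boron-based ring closure at room temperature. It sets out from 17: Miyaura borylation (B2pin2, PdCl2(dppf) with dppf = 1,1'-bis(diphenylphosphino)ferrocene, KOAc, dioxane, 85 °C) gives 2-{3-[14-(3,5-dimethoxy-4-(methoxymethoxy)phenyl)tetradecyl]-5-methoxyphenyl}-4,4,5,5-tetramethyl-1,3,2-dioxaborolane F1. Cleavage of the pinacol ester and the MOM acetal (NaIO4, THF/H2O, then HCl, MeOH, 40 °C) gives {3-[14-(4-hydroxy-3,5-dimethoxyphenyl)tetradecyl]-5-methoxyphenyl}boronic acid F2. Chan–Lam–Evans coupling under high dilution (Cu(OAc)2, pyridine, 4 Å sieves, CH2Cl2, air, rt, 1 mM) closes the ring and comes back to the route at 19.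

Step 7 (Claisen–Schmidt condensation) may stall with the electron-rich aldehyde or give some methylene-side or Michael by-products. The fallback keeps the same bond but makes it as a kinetically directed aldol in separate stages. It sets out from 10: LiN(SiMe3)2 (THF, −78 °C) gives the methyl-side lithium enolate of 13-(3-bromo-5-methoxyphenyl)tridecan-2-one F3, which adds to 12 at −78 °C to give aldol 13, now isolated after NH4Cl quench. MsCl/Et3N (CH2Cl2, 0 °C) converts 13 into the benzylic mesylate, 14-(3-bromo-5-methoxyphenyl)-1-[3,5-dimethoxy-4-(methoxymethoxy)phenyl]-3-oxotetradecyl methanesulfonate F4, and DBU eliminates it, coming back to the route at 14.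

Step 9 (Wolff–Kishner reduction) could cost some aryl bromide or an aryl methyl ether at 200 °C. The fallback avoids hot base by deoxygenating through the alcohol. It sets out from 15: NaBH4 (MeOH, 0 °C) gives racemic 14-(3-bromo-5-methoxyphenyl)-1-[3,5-dimethoxy-4-(methoxymethoxy)phenyl]tetradecan-3-ol F5. TsCl/pyridine/DMAP gives the tosylate, 14-(3-bromo-5-methoxyphenyl)-1-[3,5-dimethoxy-4-(methoxymethoxy)phenyl]tetradecan-3-yl 4-methylbenzenesulfonate F6. Hydride displacement with LiBHEt3 (THF, 0 °C → rt) comes back to the route at 17.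

**Further compounds**
F1 | step 11 | 2-{3-[14-(3,5-dimethoxy-4-(methoxymethoxy)phenyl)tetradecyl]-5-methoxyphenyl}-4,4,5,5-tetramethyl-1,3,2-dioxaborolane | COCOc1c(OC)cc(cc1OC)CCCCCCCCCCCCCCc1cc(OC)cc(c1)B1OC(C)(C)C(C)(C)O1
F2 | step 11 | {3-[14-(4-hydroxy-3,5-dimethoxyphenyl)tetradecyl]-5-methoxyphenyl}boronic acid | COc1cc(cc(OC)c1O)CCCCCCCCCCCCCCc1cc(OC)cc(c1)B(O)O
F3 | step 7 | lithium enolate of 13-(3-bromo-5-methoxyphenyl)tridecan-2-one (methyl side) | [Li]OC(=C)CCCCCCCCCCCc1cc(Br)cc(OC)c1
F4 | step 7 | 14-(3-bromo-5-methoxyphenyl)-1-[3,5-dimethoxy-4-(methoxymethoxy)phenyl]-3-oxotetradecyl methanesulfonate (racemic) | COCOc1c(OC)cc(cc1OC)C(OS(C)(=O)=O)CC(=O)CCCCCCCCCCCc1cc(Br)cc(OC)c1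
F5 | step 9 | 14-(3-bromo-5-methoxyphenyl)-1-[3,5-dimethoxy-4-(methoxymethoxy)phenyl]tetradecan-3-ol (racemic) | COCOc1c(OC)cc(cc1OC)CCC(O)CCCCCCCCCCCc1cc(Br)cc(OC)c1
F6 | step 9 | 14-(3-bromo-5-methoxyphenyl)-1-[3,5-dimethoxy-4-(methoxymethoxy)phenyl]tetradecan-3-yl 4-methylbenzenesulfonate (racemic) | COCOc1c(OC)cc(cc1OC)CCC(OS(=O)(=O)c1ccc(C)cc1)CCCCCCCCCCCc1cc(Br)cc(OC)c1
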